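**Strategy**

Everything rests on treating the resorcinol ring as a masked 5-alkylcyclohexane-1,3-dione: the benzene ring carries the C17 chain on C1 and hydroxyls on C3 and C5, so cutting C1–C6 and C4–C5 leaves dimethyl malonate and a methyl (E)-enone whose β-carbon becomes C1. In one operation, methoxide-mediated conjugate addition followed by Claisen closure forges both bonds and the six-membered carbocycle. The enone is a linear C21 chain that already holds the isolated Z-alkene (Wittig) and the S carbinol from (S)-propylene oxide, masked as a triisopropylsilyl ether. Decarboxylation, silyl dienol ether formation, DDQ dehydrogenation and global desilylation then deliver the target.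

Key step: step 7

**Remarks on the design**

- Assumption: compounds 17, 18 and 19 are drawn as keto tautomers although they will be largely enolised; this does not change the chemistry.
- The target is 5-[(8Z,16S)-16-hydroxyheptadec-8-en-1-yl]benzene-1,3-diol. Its Z-alkene is isolated, with seven CH2 groups towards the ring and six towards the carbinol.
- The carbinol is carried as a triisopropylsilyl (TIPS) ether. This group is chosen because it must survive refluxing methoxide, hot aqueous hydroxide and the warm acidic decarboxylation, and still leave with fluoride in the last step.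
- The C6 unit is 1-bromo-6-chlorohexane. Its chloride becomes the leaving group for the phosphonium salt, so no alcohol protection, deprotection or halogenation is needed on that terminus.

**Route**

Step 1
Reactants: 1 1-bromo-6-chlorohexane; 2 (S)-propylene oxide [(2S)-2-methyloxirane]
Product: 4 (2S)-9-chlorononan-2-ol, via 6-chlorohexylmagnesium bromide 3 (not isolated)
Conditions: Mg, THF, 25–40 °C; then CuBr·SMe2 (5 mol%), 2, −30 to 0 °C; 1 M HCl quench
Reagents that add atoms: none
Why: Magnesium inserts into C–Br much faster than into C–Cl, and the copper-catalysed Grignard opening of a terminal epoxide is an SN2 attack at the unsubstituted CH2, so the oxygen-bearing carbon is untouched and the S configuration of 2 is carried unchanged into 4.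

Step 2
Reactants: 4 (2S)-9-chlorononan-2-ol
Product: 5 {[(2S)-9-chlorononan-2-yl]oxy}tri(propan-2-yl)silane
Conditions: TIPSOTf, 2,6-lutidine, CH2Cl2, 0 °C to rt
Reagents that add atoms: triisopropylsilyl trifluoromethanesulfonate, CC(C)[Si](C(C)C)(C(C)C)OS(=O)(=O)C(F)(F)F
Why: O-Silylation of a secondary alcohol with a silyl triflate and a hindered pyridine base is routine, and the primary chloride is inert to it.

Step 3
Reactants: 5 {[(2S)-9-chlorononan-2-yl]oxy}tri(propan-2-yl)silane
Product: 7 triphenyl[(8S)-8-(triisopropylsilyloxy)nonyl]phosphonium iodide, via alkyl iodide 6 (not isolated)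
Conditions: NaI, PPh3, MeCN, reflux
Reagents that add atoms: sodium iodide, [Na+].[I-]; triphenylphosphine, c1ccc(cc1)P(c1ccccc1)c1ccccc1
Why: In-flask Finkelstein exchange feeds the primary iodide to SN2 quaternisation by the phosphine, a standard way to turn alkyl chlorides into phosphonium iodides under neutral conditions that the silyl ether tolerates.

Step 4
Reactants: 7 triphenyl[(8S)-8-(triisopropylsilyloxy)nonyl]phosphonium iodide; 8 methyl 9-oxononanoate
Product: 10 methyl (9Z,17S)-17-(triisopropylsilyloxy)octadec-9-enoate, via phosphonium ylide 9 (not isolated)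
Conditions: NaN(SiMe3)2, THF, −78 to 0 °C; then 8, −78 °C to rt
Reagents that add atoms: none
Why: Wittig olefination with a non-stabilised ylide under lithium-free conditions at low temperature goes through the kinetically preferred cis-oxaphosphetane and should be highly Z-selective, and the ylide attacks the aldehyde of 8 far faster than its ester.

Step 5
Reactants: 10 methyl (9Z,17S)-17-(triisopropylsilyloxy)octadec-9-enoate
Product: 12 (9Z,17S)-17-(triisopropylsilyloxy)octadec-9-enal, via aluminium hemiacetal 11 (not isolated)
Conditions: i-Bu2AlH (1.1 equiv), CH2Cl2, −78 °C; aq. KNaC4H4O6 work-up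
Reagents that add atoms: none
Why: Partial reduction of a methyl ester with one equivalent of i-Bu2AlH at −78 °C stops at the tetrahedral aluminium hemiacetal 11, which releases the aldehyde only on aqueous work-up, while alkene and silyl ether are untouched.

Step 6
Reactants: 12 (9Z,17S)-17-(triisopropylsilyloxy)octadec-9-enal; 13 1-(triphenylphosphoranylidene)propan-2-one
Product: 14 (3E,12Z,20S)-20-(triisopropylsilyloxy)henicosa-3,12-dien-2-one
Conditions: toluene, 90 °C
Reagents that add atoms: none
Why: Wittig olefination of an aliphatic aldehyde with an acyl-stabilised ylide is reliably E-selective and leaves the isolated Z-alkene and the silyl ether alone.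

Step 7
Reactants: 14 (3E,12Z,20S)-20-(triisopropylsilyloxy)henicosa-3,12-dien-2-one; 15 dimethyl malonate
Product: 17 methyl 2,4-dioxo-6-[(8Z,16S)-16-(triisopropylsilyloxy)heptadec-8-en-1-yl]cyclohexane-1-carboxylate, via Michael adduct 16 (not isolated)
Conditions: NaOMe (1.2 equiv), MeOH–THF, reflux; then cold 1 M HCl to pH 4
Reagents that add atoms: none
Why: The malonate anion adds to C4 (the β-carbon) of enone 14 to give adduct 16, the enolate on the methyl side of its ketone then attacks one malonate ester carbonyl and expels methoxide, and deprotonation of the resulting cyclic β-diketone pulls the reversible steps forward. The closest known reaction type is the Michael–Claisen (Dieckmann-type) annulation of alk-3-en-2-ones with malonate esters, the classical entry to 5-alkylcyclohexane-1,3-diones. The six-membered carbocycle closes by a 6-(enolendo)-exo-trig acyl substitution. The two new sp3 ring centres (C1 and C6 of the cyclohexane) form without control, C1 is epimerisable, and both are erased in steps 8 to 10, while the remote S carbinol centre is not involved. The step needs 1,4- over 1,2-addition, secured by the soft stabilised malonate anion and the reversibility of carbonyl addition, and a single mode of closure, secured because only the methyl-side enolate reaches an ester through a six-membered transition state. The isolated Z-alkene and the TIPS ether are inert to methoxide.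

Step 8
Reactants: 17 methyl 2,4-dioxo-6-[(8Z,16S)-16-(triisopropylsilyloxy)heptadec-8-en-1-yl]cyclohexane-1-carboxylate
Product: 19 5-[(8Z,16S)-16-(triisopropylsilyloxy)heptadec-8-en-1-yl]cyclohexane-1,3-dione, via β-keto acid 18 (not isolated)
Conditions: 2 M NaOH, MeOH–THF, 65 °C; then 1 M HCl to pH 3–4, 50 °C
Reagents that add atoms: none
Why: Saponification followed by acidification gives the β-keto acid 18, which loses CO2 through the usual cyclic transition state on gentle warming, and the TIPS ether is stable to hydroxide and should survive the brief mildly acidic stage.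

Step 9
Reactants: 19 5-[(8Z,16S)-16-(triisopropylsilyloxy)heptadec-8-en-1-yl]cyclohexane-1,3-dione
Product: 20 1,3-bis(tert-butyldimethylsilyloxy)-5-[(8Z,16S)-16-(triisopropylsilyloxy)heptadec-8-en-1-yl]cyclohexa-1,3-diene
Conditions: TBSOTf (2.5 equiv), Et3N (4 equiv), CH2Cl2, 0 °C to rt; pentane/cold aq. NaHCO3 work-up, used crude
Reagents that add atoms: tert-butyldimethylsilyl trifluoromethanesulfonate, CC(C)(C)[Si](C)(C)OS(=O)(=O)C(F)(F)F
Why: Soft enolisation of a 1,3-diketone with two equivalents of silyl triflate and triethylamine is the established route to 1,3-bis(silyloxy)-1,3-dienes, and because the dione is symmetric about the C2–C5 axis either direction of the second enolisation gives the same diene, whose ring sp3 centre is lost in step 10.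

Step 10
Reactants: 20 1,3-bis(tert-butyldimethylsilyloxy)-5-[(8Z,16S)-16-(triisopropylsilyloxy)heptadec-8-en-1-yl]cyclohexa-1,3-diene
Product: 21 1,3-bis(tert-butyldimethylsilyloxy)-5-[(8Z,16S)-16-(triisopropylsilyloxy)heptadec-8-en-1-yl]benzene
Conditions: DDQ (1.15 equiv), 2,4,6-collidine, toluene, 0 °C to rt
Reagents that add atoms: none
Why: DDQ dehydrogenation of a silyl dienol ether should work because hydride loss from C5–H gives a pentadienyl cation stabilised by both silyloxy groups and proton loss from C6 then aromatises the ring, an oxidation far easier than any at the isolated Z-alkene, while collidine keeps the medium non-acidic.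

Step 11
Reactants: 21 1,3-bis(tert-butyldimethylsilyloxy)-5-[(8Z,16S)-16-(triisopropylsilyloxy)heptadec-8-en-1-yl]benzene
Product: 22 Hansfordiol E, 5-[(8Z,16S)-16-hydroxyheptadec-8-en-1-yl]benzene-1,3-diol
Conditions: Bu4NF (5 equiv), THF, 0 °C to rt, Ar; then AcOH, H2O
Reagents that add atoms: none
Why: Fluoride-mediated desilylation, driven by the strong Si–F bond, removes the two aryl silyl ethers quickly and the secondary TIPS ether more slowly, and simply unmasks the S carbinol without touching the alkene.

**Compound list**

1 | 1-bromo-6-chlorohexane | ClCCCCCCBr | starting material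
2 | (S)-propylene oxide, (2S)-2-methyloxirane | C[C@H]1CO1 | starting material
3 | 6-chlorohexylmagnesium bromide | ClCCCCCC[Mg]Br | intermediate (not isolated)
4 | (2S)-9-chlorononan-2-ol | C[C@H](O)CCCCCCCCl | intermediate
5 | {[(2S)-9-chlorononan-2-yl]oxy}tri(propan-2-yl)silane | C[C@H](O[Si](C(C)C)(C(C)C)C(C)C)CCCCCCCCl | intermediate
6 | {[(2S)-9-iodononan-2-yl]oxy}tri(propan-2-yl)silane | C[C@H](O[Si](C(C)C)(C(C)C)C(C)C)CCCCCCCI | intermediate (not isolated)
7 | triphenyl[(8S)-8-(triisopropylsilyloxy)nonyl]phosphonium iodide | C[C@H](O[Si](C(C)C)(C(C)C)C(C)C)CCCCCCC[P+](c1ccccc1)(c1ccccc1)c1ccccc1.[I-] | intermediate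
8 | methyl 9-oxononanoate | COC(=O)CCCCCCCC=O | starting material
9 | triphenyl[(8S)-8-(triisopropylsilyloxy)nonylidene]phosphorane | C[C@H](O[Si](C(C)C)(C(C)C)C(C)C)CCCCCCC=P(c1ccccc1)(c1ccccc1)c1ccccc1 | intermediate (not isolated)
10 | methyl (9Z,17S)-17-(triisopropylsilyloxy)octadec-9-enoate | COC(=O)CCCCCCC/C=C\CCCCCC[C@H](C)O[Si](C(C)C)(C(C)C)C(C)C | intermediate
11 | diisobutylaluminium hemiacetal of 10, {[(9Z,17S)-1-methoxy-17-(triisopropylsilyloxy)octadec-9-en-1-yl]oxy}bis(2-methylpropyl)alumane (hemiacetal carbon uncontrolled) | COC(O[Al](CC(C)C)CC(C)C)CCCCCCC/C=C\CCCCCC[C@H](C)O[Si](C(C)C)(C(C)C)C(C)C | intermediate (not isolated)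
12 | (9Z,17S)-17-(triisopropylsilyloxy)octadec-9-enal | O=CCCCCCCC/C=C\CCCCCC[C@H](C)O[Si](C(C)C)(C(C)C)C(C)C | intermediate
13 | 1-(triphenylphosphoranylidene)propan-2-one | CC(=O)C=P(c1ccccc1)(c1ccccc1)c1ccccc1 | starting material
14 | (3E,12Z,20S)-20-(triisopropylsilyloxy)henicosa-3,12-dien-2-one | CC(=O)/C=C/CCCCCCC/C=C\CCCCCC[C@H](C)O[Si](C(C)C)(C(C)C)C(C)C | intermediate (key-step precursor)
15 | dimethyl malonate | COC(=O)CC(=O)OC | starting material
16 | dimethyl 2-[(12Z,20S)-2-oxo-20-(triisopropylsilyloxy)henicos-12-en-4-yl]propanedioate (C4 uncontrolled) | COC(=O)C(C(=O)OC)C(CC(C)=O)CCCCCCC/C=C\CCCCCC[C@H](C)O[Si](C(C)C)(C(C)C)C(C)C | intermediate (not isolated)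
17 | methyl 2,4-dioxo-6-[(8Z,16S)-16-(triisopropylsilyloxy)heptadec-8-en-1-yl]cyclohexane-1-carboxylate (ring C1 and C6 uncontrolled) | COC(=O)C1C(=O)CC(=O)CC1CCCCCCC/C=C\CCCCCC[C@H](C)O[Si](C(C)C)(C(C)C)C(C)C | intermediate (key-step product)
18 | 2,4-dioxo-6-[(8Z,16S)-16-(triisopropylsilyloxy)heptadec-8-en-1-yl]cyclohexane-1-carboxylic acid | OC(=O)C1C(=O)CC(=O)CC1CCCCCCC/C=C\CCCCCC[C@H](C)O[Si](C(C)C)(C(C)C)C(C)C | intermediate (not isolated)
19 | 5-[(8Z,16S)-16-(triisopropylsilyloxy)heptadec-8-en-1-yl]cyclohexane-1,3-dione | O=C1CC(=O)CC(CCCCCCC/C=C\CCCCCC[C@H](C)O[Si](C(C)C)(C(C)C)C(C)C)C1 | intermediate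
20 | 1,3-bis(tert-butyldimethylsilyloxy)-5-[(8Z,16S)-16-(triisopropylsilyloxy)heptadec-8-en-1-yl]cyclohexa-1,3-diene (ring C5 uncontrolled) | CC(C)(C)[Si](C)(C)OC1=CC(O[Si](C)(C)C(C)(C)C)=CC(CCCCCCC/C=C\CCCCCC[C@H](C)O[Si](C(C)C)(C(C)C)C(C)C)C1 | intermediate
21 | 1,3-bis(tert-butyldimethylsilyloxy)-5-[(8Z,16S)-16-(triisopropylsilyloxy)heptadec-8-en-1-yl]benzene | CC(C)(C)[Si](C)(C)Oc1cc(O[Si](C)(C)C(C)(C)C)cc(CCCCCCC/C=C\CCCCCC[C@H](C)O[Si](C(C)C)(C(C)C)C(C)C)c1 | intermediate
22 | Hansfordiol E, 5-[(8Z,16S)-16-hydroxyheptadec-8-en-1-yl]benzene-1,3-diol | C[C@H](O)CCCCCC/C=C\CCCCCCCc1cc(O)cc(O)c1 | target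

**Step count and risk**

Total step count: 11. Longest linear sequence: 11 steps (1 and 2 to 22).

Steps most likely to fail:

1. Step 10 (with step 9 feeding it). The moisture-sensitive dienol ether may revert to the dione before hydride abstraction, or DDQ may add to the electron-rich diene instead of dehydrogenating it. The fallback sets out from dione 19, bypasses steps 9 and 10, and returns to the route at target 22. Mono-O-silylation of 19 (TIPSCl, Et3N, CH2Cl2) should give the vinylogous silyl ester 3-(triisopropylsilyloxy)-5-[(8Z,16S)-16-(triisopropylsilyloxy)heptadec-8-en-1-yl]cyclohex-2-en-1-one F1. Deprotonation at C6 with LiN(i-Pr)2 in THF at −78 °C and treatment of the enolate in the same flask with N-tert-butylbenzenesulfinimidoyl chloride (Mukaiyama dehydrogenation) introduces the C5–C6 unsaturation, and the ring aromatises to 3-(triisopropylsilyloxy)-5-[(8Z,16S)-16-(triisopropylsilyloxy)heptadec-8-en-1-yl]phenol F2. Bu4NF under the conditions of step 11 then removes both silyl groups to give 22.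

2. Step 7. Methoxide may trigger self-condensation of the enolisable methyl enone, or the conjugate addition may reverse before ring closure, and the lipophilic chain may dissolve poorly. The fallback sets out from aldehyde 12 and returns at keto ester 17 with the roles of the partners exchanged. Horner–Wadsworth–Emmons olefination of 12 with trimethyl phosphonoacetate (NaH, THF) should give methyl (2E,11Z,19S)-19-(triisopropylsilyloxy)icosa-2,11-dienoate F3, an acceptor with no enolisable ketone. Methyl acetoacetate and NaOMe in MeOH–THF at reflux add to it to form dimethyl 2-acetyl-3-[(8Z,16S)-16-(triisopropylsilyloxy)heptadec-8-en-1-yl]pentanedioate F4, whose acetyl enolate closes onto the chain ester to give the same compound 17.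

3. Step 5. The tetrahedral aluminium intermediate may collapse before the quench, so that the aldehyde is reduced further to the alcohol. The fallback sets out from ester 10 and returns at aldehyde 12. Full reduction with LiAlH4 (THF, 0 °C) should give (9Z,17S)-17-(triisopropylsilyloxy)octadec-9-en-1-ol F5, which Dess–Martin periodinane (NaHCO3, CH2Cl2) oxidises to 12.

Further compounds
F1 | step 10 | 3-(triisopropylsilyloxy)-5-[(8Z,16S)-16-(triisopropylsilyloxy)heptadec-8-en-1-yl]cyclohex-2-en-1-one | O=C1C=C(O[Si](C(C)C)(C(C)C)C(C)C)CC(CCCCCCC/C=C\CCCCCC[C@H](C)O[Si](C(C)C)(C(C)C)C(C)C)C1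
F2 | step 10 | 3-(triisopropylsilyloxy)-5-[(8Z,16S)-16-(triisopropylsilyloxy)heptadec-8-en-1-yl]phenol | Oc1cc(O[Si](C(C)C)(C(C)C)C(C)C)cc(CCCCCCC/C=C\CCCCCC[C@H](C)O[Si](C(C)C)(C(C)C)C(C)C)c1
F3 | step 7 | methyl (2E,11Z,19S)-19-(triisopropylsilyloxy)icosa-2,11-dienoate | COC(=O)/C=C/CCCCCCC/C=C\CCCCCC[C@H](C)O[Si](C(C)C)(C(C)C)C(C)C
F4 | step 7 | dimethyl 2-acetyl-3-[(8Z,16S)-16-(triisopropylsilyloxy)heptadec-8-en-1-yl]pentanedioate | COC(=O)CC(CCCCCCC/C=C\CCCCCC[C@H](C)O[Si](C(C)C)(C(C)C)C(C)C)C(C(C)=O)C(=O)OC
F5 | step 5 | (9Z,17S)-17-(triisopropylsilyloxy)octadec-9-en-1-ol | OCCCCCCCC/C=C\CCCCCC[C@H](C)O[Si](C(C)C)(C(C)C)C(C)C
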